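## Retrosynthetic overview

1. Ring numbering used throughout: C1 ketone, C2 (bears CH2OH), C3 (=CH), C4 (isobutyrate), C5 (isopropyl), C6 (enoate ester). In the single carbocycle the contiguous atoms C1–C6–C5–C4–C3 show the pattern C=O / CH–O / CH–iPr / CH–O / CH of a 2,4-dioxygenated 3-isopropylcyclopentanone. Only C2 therefore has to be slipped in between C1 and C3.
2. Last bonds made: side-chain O–Si cleavage (fluoride), C2–CH2OH (Stille on a 2-bromoenone), C4–O (Mitsunobu with inversion), and the C6 O–acyl bond (Steglich, with the acid from an E-selective Wittig).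
3. Core: the 2-bromocyclohexenone is traced back to the dibromocarbene adduct of the kinetic trimethylsilyl enol ether of that cyclopentanone. The carbene carbon becomes C2.
4. The cyclopentanone derives from (R)-4-silyloxycyclopentenone by anti 1,4-addition of isopropyl, silyl trapping and Rubottom oxidation.
5. Ring order: the five-membered ring is bought, a cyclopropane is fused to it in passing, and opening of that bicycle delivers the six-membered ring, the only ring of the target.

Key step: step 4

Assumption: cyclopropane 10 is drawn as the adduct formed on the face opposite the two flanking silyloxy groups. Both of its new centres become sp2 in the same flask, so this assignment has no bearing on the route.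

## Route

Step 1
Reactants: 1 (R)-4-(tert-butyldimethylsilyloxy)cyclopent-2-en-1-one; 2 isopropylmagnesium chloride
Product: 4 (3R,4R)-4-(tert-butyldimethylsilyloxy)-3-isopropyl-1-(triethylsilyloxy)cyclopent-1-ene, via chloromagnesium enolate 3 (not isolated)
Conditions: 2 (1.3 equiv), CuBr·SMe2 (10 mol %), TESCl (2 equiv), DMPU (2 equiv), THF, −78 → −30 °C; Et3N, cold aq NaHCO3
Reagents that add atoms: isopropylmagnesium chloride 2, CC(C)[Mg]Cl; chlorotriethylsilane, CC[Si](Cl)(CC)CC
Why: Copper-catalysed, chlorosilane-assisted 1,4-addition of a Grignard reagent delivers isopropyl to the enone face opposite the bulky silyloxy group, which sets the future C5 centre trans to C4–O, and O-silylation of the regiodefined enolate 3 fixes the double bond toward the future C6 before equilibration or loss of silanolate can intervene.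

Step 2
Reactants: 4 triethylsilyl enol ether
Product: 6 (2R,3S,4R)-4-(tert-butyldimethylsilyloxy)-3-isopropyl-2-(triethylsilyloxy)cyclopentan-1-one, via silyloxy epoxide 5 (not isolated)
Conditions: mCPBA (1.1 equiv), hexane, −15 → 0 °C
Reagents that add atoms: 3-chloroperbenzoic acid, O=C(OO)c1cccc(Cl)c1
Why: In this Rubottom oxidation the peracid attacks the electron-rich enol ether from the face opposite the adjacent isopropyl group and epoxide 5 collapses with migration of the triethylsilyl group to the new oxygen, so the future C6–O bond is set trans to isopropyl, which is also the more stable epimer of the α-silyloxy ketone.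

Step 3
Reactants: 6 α-triethylsilyloxy cyclopentanone
Product: 8 (3S,4S,5R)-3-(tert-butyldimethylsilyloxy)-4-isopropyl-5-(triethylsilyloxy)-1-(trimethylsilyloxy)cyclopent-1-ene, via lithium enolate 7 (not isolated)
Conditions: TMSCl (3 equiv), then LiN(iPr)2 (LDA, 1.2 equiv) dropwise, THF, −78 °C; pentane, filtration (non-aqueous work-up)
Reagents that add atoms: chlorotrimethylsilane, C[Si](C)(C)Cl
Why: Kinetic enolisation by a hindered lithium amide with the chlorosilane already present (in situ quench) takes a proton from the accessible CH2 and not from the crowded silyloxy-bearing methine, and enolate 7 is silylated at −78 °C faster than it can expel the β-silyloxy group, so the enol ether double bond lies between the future C1 and C3 and no stereocentre is touched.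

Step 4
Reactants: 8 kinetic trimethylsilyl enol ether; 9 bromoform
Product: 11 (4S,5S,6R)-2-bromo-4-(tert-butyldimethylsilyloxy)-5-isopropyl-6-(triethylsilyloxy)cyclohex-2-en-1-one, via dibromocyclopropane 10 (not isolated)
Conditions: CHBr3 (2.0 equiv), KOtBu (1.8 equiv, in portions), pentane, −30 °C → rt
Reagents that add atoms: bromoform 9, BrC(Br)Br
Why: α-Elimination of HBr from bromoform gives dibromocarbene, which adds in a concerted [2+1] fashion to the only electron-rich π bond of 8 and so forms the C2–C1 and C2–C3 bonds of cyclopropane 10. Ring strain and the donor oxygen then drive a disrotatory two-electron electrocyclic opening with departure of the endo bromide, in which the old C1–C3 bond breaks and the resulting 1-silyloxy-2-bromoallyl cation gives up its trimethylsilyl group to bromide, leaving the C1 ketone, the C2=C3 double bond and bromine on C2. The closest known reaction type is the dihalocarbene ring expansion of cyclic trimethylsilyl enol ethers to 2-halocycloalk-2-enones. The three-membered ring closes by cheletropic addition, and the six-membered ring arises by enlargement of the bicyclo[3.1.0]hexane rather than by cyclisation of a chain. No lasting stereocentre is created, because both cyclopropane centres end up sp2 and C4, C5 and C6 are spectators, so the face of carbene attack is immaterial. The selectivity required is regiochemical (insertion into C1–C3, not C1–C6) and is already fixed by the position of the double bond in 8, while keeping bromoform in excess over the base at low temperature shields the base-sensitive enone.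

Step 5
Reactants: 12 ethyl 2-(triphenylphosphoranylidene)propanoate; 13 (tert-butyldiphenylsilyloxy)acetaldehyde
Product: 14 ethyl (E)-4-(tert-butyldiphenylsilyloxy)-2-methylbut-2-enoate
Conditions: CH2Cl2, rt
Reagents that add atoms: ethyl 2-(triphenylphosphoranylidene)propanoate 12, CCOC(=O)C(C)=P(c1ccccc1)(c1ccccc1)c1ccccc1
Why: Wittig olefination with a stabilised α-methyl ylide in an aprotic solvent should give the trisubstituted enoate with the ester and the CH2O group on opposite sides, that is the E isomer.

Step 6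
Reactants: 14 ethyl enoate
Product: 16 (E)-4-(tert-butyldiphenylsilyloxy)-2-methylbut-2-enoic acid, via lithium carboxylate 15 (not isolated)
Conditions: LiOH·H2O, THF/MeOH/H2O, rt; 1 M HCl to pH 3, 0 °C
Reagents that add atoms: lithium hydroxide, [Li+].[OH-]
Why: Saponification of the unhindered ethyl ester leaves the primary tert-butyldiphenylsilyl ether and the E double bond intact, and brief cold acidification of carboxylate 15 releases the acid.

Step 7
Reactants: 11 bis-silylated bromoenone
Product: 17 (4S,5R,6R)-2-bromo-4-(tert-butyldimethylsilyloxy)-6-hydroxy-5-isopropylcyclohex-2-en-1-one (4,5-trans and 5,6-trans as in 11)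
Conditions: PPTS (0.2 equiv), MeOH/CH2Cl2 (1:1), 0 °C
Reagents that add atoms: none
Why: Acid-catalysed methanolysis discriminates silyl ethers by bulk, so the triethylsilyl ether next to the ketone is cleaved far faster than the secondary tert-butyldimethylsilyl ether, and the weak acid does not enolise C6.

Step 8
Reactants: 17 α-hydroxy bromoenone; 16 side-chain acid
Product: 19 (4S,5R,6R)-2-bromo-4-(tert-butyldimethylsilyloxy)-5-isopropyl-6-{[(E)-4-(tert-butyldiphenylsilyloxy)-2-methylbut-2-enoyl]oxy}cyclohex-2-en-1-one, via O-acylisourea 18 (not isolated)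
Conditions: DCC (1.3 equiv), DMAP (0.1 equiv), CH2Cl2, 0 °C → rt
Reagents that add atoms: acid 16, C/C(=C\CO[Si](c1ccccc1)(c1ccccc1)C(C)(C)C)C(=O)O
Why: In this Steglich esterification DCC activates 16 as O-acylisourea 18 and DMAP relays the acyl group to the C6 hydroxyl without touching the C6–O bond, and any base-induced equilibration at C6 is harmless because the 5,6-trans isomer is the more stable one.

Step 9
Reactants: 19 C6 ester
Product: 20 (4S,5S,6R)-2-bromo-4-hydroxy-5-isopropyl-6-{[(E)-4-(tert-butyldiphenylsilyloxy)-2-methylbut-2-enoyl]oxy}cyclohex-2-en-1-one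
Conditions: TFA/H2O (9:1), CH2Cl2, 0 °C
Reagents that add atoms: none
Why: Protic hydrolysis removes the tert-butyldimethylsilyl ether while the much more acid-resistant tert-butyldiphenylsilyl ether, the ester and the bromoenone persist, and ionisation at C4 is not expected because such a cation would be destabilised by the enone.

Step 10
Reactants: 20 C4 alcohol; 21 isobutyric acid
Product: 23 (4R,5S,6R)-2-bromo-4-(isobutyryloxy)-5-isopropyl-6-{[(E)-4-(tert-butyldiphenylsilyloxy)-2-methylbut-2-enoyl]oxy}cyclohex-2-en-1-one, via alkoxyphosphonium isobutyrate 22 (not isolated)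
Conditions: PPh3 (2 equiv) and DIAD (2 equiv) premixed, then 21 (2.5 equiv) and 20, toluene, 0 °C → rt
Reagents that add atoms: isobutyric acid 21, CC(C)C(=O)O
Why: In this Mitsunobu reaction the C4 hydroxyl is activated as phosphonium salt 22 and displaced by isobutyrate in an SN2 process with inversion, which turns the 4,5-trans into the required 4,5-cis relationship, a change analogous to the known inversion of equatorial cyclohexanols flanked by an isopropyl group and helped here by the allylic position.

Step 11
Reactants: 23 C4-inverted bromoenone diester; 24 (tributylstannyl)methanol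
Product: 25 (4S,5S,6R)-2-(hydroxymethyl)-4-(isobutyryloxy)-5-isopropyl-6-{[(E)-4-(tert-butyldiphenylsilyloxy)-2-methylbut-2-enoyl]oxy}cyclohex-2-en-1-one
Conditions: 24 (1.5 equiv), Pd2(dba)3 (5 mol %), AsPh3 (20 mol %), CuI (10 mol %), degassed NMP, 50 °C
Reagents that add atoms: (tributylstannyl)methanol 24, CCCC[Sn](CCCC)(CCCC)CO
Why: In this Stille coupling zerovalent palladium should insert into the activated C2–Br bond of the α-bromoenone faster than it ionises the hindered allylic isobutyrate, and tin transfers the hydroxymethyl group in preference to butyl, a known way to hydroxymethylate oxygenated 2-halocyclohexenones without protecting the alcohol and without affecting any stereocentre (the C4 descriptor changes only because the priorities change).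

Step 12
Reactants: 25 silyl-protected hydroxymethyl enone
Product: 26 CNP0254776.1: (4S,5S,6R)-6-{[(E)-4-hydroxy-2-methylbut-2-enoyl]oxy}-2-(hydroxymethyl)-4-(isobutyryloxy)-5-isopropylcyclohex-2-en-1-one
Conditions: HF·pyridine, excess pyridine, THF, 0 °C → rt
Reagents that add atoms: none
Why: Pyridine-buffered HF cleaves the remaining silyl ether through formation of the strong Si–F bond under weakly acidic conditions that should cause no ester migration, β-elimination or E/Z isomerisation.

## Compound list

1 | (R)-4-(tert-butyldimethylsilyloxy)cyclopent-2-en-1-one | O=C1C=C[C@H](O[Si](C)(C)C(C)(C)C)C1 | starting material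
2 | isopropylmagnesium chloride | CC(C)[Mg]Cl | starting material
3 | chloromagnesium (3R,4R)-4-(tert-butyldimethylsilyloxy)-3-isopropylcyclopent-1-en-1-olate | Cl[Mg]OC1=C[C@@H](C(C)C)[C@H](O[Si](C)(C)C(C)(C)C)C1 | intermediate
4 | (3R,4R)-4-(tert-butyldimethylsilyloxy)-3-isopropyl-1-(triethylsilyloxy)cyclopent-1-ene | CC[Si](CC)(CC)OC1=C[C@@H](C(C)C)[C@H](O[Si](C)(C)C(C)(C)C)C1 | intermediate
5 | 3-(tert-butyldimethylsilyloxy)-4-isopropyl-1-(triethylsilyloxy)-6-oxabicyclo[3.1.0]hexane, oxirane oxygen anti to isopropyl | CC[Si](CC)(CC)O[C@@]12O[C@@H]1[C@@H](C(C)C)[C@H](O[Si](C)(C)C(C)(C)C)C2 | intermediate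
6 | (2R,3S,4R)-4-(tert-butyldimethylsilyloxy)-3-isopropyl-2-(triethylsilyloxy)cyclopentan-1-one | CC[Si](CC)(CC)O[C@H]1C(=O)C[C@@H](O[Si](C)(C)C(C)(C)C)[C@@H]1C(C)C | intermediate
7 | lithium (3S,4S,5R)-3-(tert-butyldimethylsilyloxy)-4-isopropyl-5-(triethylsilyloxy)cyclopent-1-en-1-olate | [Li]OC1=C[C@@H](O[Si](C)(C)C(C)(C)C)[C@H](C(C)C)[C@H]1O[Si](CC)(CC)CC | intermediate
8 | (3S,4S,5R)-3-(tert-butyldimethylsilyloxy)-4-isopropyl-5-(triethylsilyloxy)-1-(trimethylsilyloxy)cyclopent-1-ene | C[Si](C)(C)OC1=C[C@@H](O[Si](C)(C)C(C)(C)C)[C@H](C(C)C)[C@H]1O[Si](CC)(CC)CC | intermediate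
9 | bromoform | BrC(Br)Br | starting material
10 | 6,6-dibromo-4-(tert-butyldimethylsilyloxy)-3-isopropyl-2-(triethylsilyloxy)-1-(trimethylsilyloxy)bicyclo[3.1.0]hexane, CBr2 bridge anti to the two flanking silyloxy groups | C[Si](C)(C)O[C@]12[C@H](C1(Br)Br)[C@@H](O[Si](C)(C)C(C)(C)C)[C@H](C(C)C)[C@H]2O[Si](CC)(CC)CC | intermediate
11 | (4S,5S,6R)-2-bromo-4-(tert-butyldimethylsilyloxy)-5-isopropyl-6-(triethylsilyloxy)cyclohex-2-en-1-one | CC[Si](CC)(CC)O[C@H]1C(=O)C(Br)=C[C@@H](O[Si](C)(C)C(C)(C)C)[C@@H]1C(C)C | intermediate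
12 | ethyl 2-(triphenylphosphoranylidene)propanoate | CCOC(=O)C(C)=P(c1ccccc1)(c1ccccc1)c1ccccc1 | starting material
13 | (tert-butyldiphenylsilyloxy)acetaldehyde | O=CCO[Si](c1ccccc1)(c1ccccc1)C(C)(C)C | starting material
14 | ethyl (E)-4-(tert-butyldiphenylsilyloxy)-2-methylbut-2-enoate | C/C(=C\CO[Si](c1ccccc1)(c1ccccc1)C(C)(C)C)C(=O)OCC | intermediate
15 | lithium (E)-4-(tert-butyldiphenylsilyloxy)-2-methylbut-2-enoate | C/C(=C\CO[Si](c1ccccc1)(c1ccccc1)C(C)(C)C)C(=O)[O-].[Li+] | intermediate
16 | (E)-4-(tert-butyldiphenylsilyloxy)-2-methylbut-2-enoic acid | C/C(=C\CO[Si](c1ccccc1)(c1ccccc1)C(C)(C)C)C(=O)O | intermediate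
17 | (4S,5R,6R)-2-bromo-4-(tert-butyldimethylsilyloxy)-6-hydroxy-5-isopropylcyclohex-2-en-1-one | O[C@H]1C(=O)C(Br)=C[C@@H](O[Si](C)(C)C(C)(C)C)[C@@H]1C(C)C | intermediate
18 | O-acylisourea from 16 and DCC | C/C(=C\CO[Si](c1ccccc1)(c1ccccc1)C(C)(C)C)C(=O)OC(=NC1CCCCC1)NC1CCCCC1 | intermediate
19 | (4S,5R,6R)-2-bromo-4-(tert-butyldimethylsilyloxy)-5-isopropyl-6-{[(E)-4-(tert-butyldiphenylsilyloxy)-2-methylbut-2-enoyl]oxy}cyclohex-2-en-1-one | C/C(=C\CO[Si](c1ccccc1)(c1ccccc1)C(C)(C)C)C(=O)O[C@H]1C(=O)C(Br)=C[C@@H](O[Si](C)(C)C(C)(C)C)[C@@H]1C(C)C | intermediate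
20 | (4S,5S,6R)-2-bromo-4-hydroxy-5-isopropyl-6-{[(E)-4-(tert-butyldiphenylsilyloxy)-2-methylbut-2-enoyl]oxy}cyclohex-2-en-1-one | C/C(=C\CO[Si](c1ccccc1)(c1ccccc1)C(C)(C)C)C(=O)O[C@H]1C(=O)C(Br)=C[C@@H](O)[C@@H]1C(C)C | intermediate
21 | isobutyric acid | CC(C)C(=O)O | starting material
22 | C4 alkoxytriphenylphosphonium isobutyrate of 20 | C/C(=C\CO[Si](c1ccccc1)(c1ccccc1)C(C)(C)C)C(=O)O[C@H]1C(=O)C(Br)=C[C@@H](O[P+](c2ccccc2)(c2ccccc2)c2ccccc2)[C@@H]1C(C)C.CC(C)C(=O)[O-] | intermediate
23 | (4R,5S,6R)-2-bromo-4-(isobutyryloxy)-5-isopropyl-6-{[(E)-4-(tert-butyldiphenylsilyloxy)-2-methylbut-2-enoyl]oxy}cyclohex-2-en-1-one | C/C(=C\CO[Si](c1ccccc1)(c1ccccc1)C(C)(C)C)C(=O)O[C@H]1C(=O)C(Br)=C[C@H](OC(=O)C(C)C)[C@@H]1C(C)C | intermediate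
24 | (tributylstannyl)methanol | CCCC[Sn](CCCC)(CCCC)CO | starting material
25 | (4S,5S,6R)-2-(hydroxymethyl)-4-(isobutyryloxy)-5-isopropyl-6-{[(E)-4-(tert-butyldiphenylsilyloxy)-2-methylbut-2-enoyl]oxy}cyclohex-2-en-1-one | C/C(=C\CO[Si](c1ccccc1)(c1ccccc1)C(C)(C)C)C(=O)O[C@H]1C(=O)C(CO)=C[C@H](OC(=O)C(C)C)[C@@H]1C(C)C | intermediate
26 | CNP0254776.1, (4S,5S,6R)-6-{[(E)-4-hydroxy-2-methylbut-2-enoyl]oxy}-2-(hydroxymethyl)-4-(isobutyryloxy)-5-isopropylcyclohex-2-en-1-one | C/C(=C\CO)C(=O)O[C@H]1C(=O)C(CO)=C[C@H](OC(=O)C(C)C)[C@@H]1C(C)C | target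

## Step count and risks

Total step count: 12. Longest linear sequence: 10 (steps 1–4 and 7–12). Steps 5 and 6 build the side-chain acid in parallel.

**Step 4 (ring enlargement).**
- What may go wrong: tert-butoxide may cleave the trimethylsilyl enol ether faster than the carbene is captured at the doubly flanked double bond. The base may also epimerise or eliminate the enone once it has formed.
- The fallback sets out from 8 and comes back at 11. It delivers the extra carbon under neutral conditions and opens the ring by one-electron oxidation instead of ionisation.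
- Simmons–Smith cyclopropanation of 8 (Et2Zn, CH2I2, CH2Cl2, 0 °C) should give the silyloxycyclopropane F1.
- FeCl3 in DMF at 0 °C oxidises it to a cyclopropyloxy radical that cleaves the internal bond, and chlorine transfer gives the ring-enlarged 3-chlorocyclohexanone F2.
- Et3N in CH2Cl2 removes HCl to leave the unsubstituted cyclohexenone F3.
- Addition of Br2 in CH2Cl2 at 0 °C gives the 2,3-dibromocyclohexanone F4, which loses HBr on addition of Et3N in the same flask to give 11.

**Step 10 (Mitsunobu).**
- What may go wrong: the weakly acidic, branched carboxylic acid may displace slowly at a carbinol whose rear face is shielded by the neighbouring isopropyl group. Elimination toward a dienone, followed by aromatisation, could then take over.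
- The fallback sets out from 20 and comes back at 23. It separates activation from displacement, so the nucleophile is a crown-ether-activated carboxylate and its strength no longer depends on the pKa of the acid.
- ClCH2SO2Cl and pyridine in CH2Cl2 at 0 °C convert 20 into the C4 chloromethanesulfonate F5.
- Cs2CO3 and 21 in MeOH, followed by evaporation, give cesium isobutyrate F6.
- F5, F6 and 18-crown-6 in toluene (rt → 50 °C) should give 23 by SN2 inversion.

**Step 11 (Stille coupling).**
- What may go wrong: zerovalent palladium may ionise the allylic C4 isobutyrate in competition, or isobutyric acid may be lost thermally before the sluggish transmetalation is complete.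
- The fallback sets out from 19 and comes back at 26. It forms the C2–CH2OH bond while C4 still carries an inert silyl ether and moves the inversion behind it.
- Coupling of 19 with 24 (Pd(PPh3)4, dioxane, 90 °C) should give the C4-silylated hydroxymethyl enone F7.
- TBDPSCl and imidazole in CH2Cl2 protect the new primary alcohol as the bis(tert-butyldiphenylsilyl) ether F8.
- TFA/H2O in CH2Cl2 at 0 °C frees the C4 alcohol F9.
- Mitsunobu reaction with 21 (PPh3, DIAD, toluene) gives the C4-inverted isobutyrate F10.
- HF·pyridine in THF/pyridine removes both silyl ethers to give 26.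

## Further compounds

F1 | step 4 | 4-(tert-butyldimethylsilyloxy)-3-isopropyl-2-(triethylsilyloxy)-1-(trimethylsilyloxy)bicyclo[3.1.0]hexane, CH2 bridge anti to the flanking silyloxy groups | C[Si](C)(C)O[C@]12[C@H](C1)[C@@H](O[Si](C)(C)C(C)(C)C)[C@H](C(C)C)[C@H]2O[Si](CC)(CC)CC
F2 | step 4 | 4-(tert-butyldimethylsilyloxy)-3-chloro-5-isopropyl-6-(triethylsilyloxy)cyclohexan-1-one, epimers at C3 | CC[Si](CC)(CC)O[C@H]1C(=O)CC(Cl)[C@@H](O[Si](C)(C)C(C)(C)C)[C@@H]1C(C)C
F3 | step 4 | 4-(tert-butyldimethylsilyloxy)-5-isopropyl-6-(triethylsilyloxy)cyclohex-2-en-1-one, all-trans | CC[Si](CC)(CC)O[C@H]1C(=O)C=C[C@@H](O[Si](C)(C)C(C)(C)C)[C@@H]1C(C)C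
F4 | step 4 | 2,3-dibromo-4-(tert-butyldimethylsilyloxy)-5-isopropyl-6-(triethylsilyloxy)cyclohexan-1-one, C2 and C3 undefined | CC[Si](CC)(CC)O[C@H]1C(=O)C(Br)C(Br)[C@@H](O[Si](C)(C)C(C)(C)C)[C@@H]1C(C)C
F5 | step 10 | C4 chloromethanesulfonate of 20 | C/C(=C\CO[Si](c1ccccc1)(c1ccccc1)C(C)(C)C)C(=O)O[C@H]1C(=O)C(Br)=C[C@@H](OS(=O)(=O)CCl)[C@@H]1C(C)C
F6 | step 10 | cesium isobutyrate | CC(C)C(=O)[O-].[Cs+]
F7 | step 11 | 2-hydroxymethyl analogue of 19 | C/C(=C\CO[Si](c1ccccc1)(c1ccccc1)C(C)(C)C)C(=O)O[C@H]1C(=O)C(CO)=C[C@@H](O[Si](C)(C)C(C)(C)C)[C@@H]1C(C)C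
F8 | step 11 | tert-butyldiphenylsilyl ether of F7 | C/C(=C\CO[Si](c1ccccc1)(c1ccccc1)C(C)(C)C)C(=O)O[C@H]1C(=O)C(CO[Si](c2ccccc2)(c2ccccc2)C(C)(C)C)=C[C@@H](O[Si](C)(C)C(C)(C)C)[C@@H]1C(C)C
F9 | step 11 | C4 alcohol from F8 | C/C(=C\CO[Si](c1ccccc1)(c1ccccc1)C(C)(C)C)C(=O)O[C@H]1C(=O)C(CO[Si](c2ccccc2)(c2ccccc2)C(C)(C)C)=C[C@@H](O)[C@@H]1C(C)C
F10 | step 11 | C4-inverted isobutyrate from F9 | C/C(=C\CO[Si](c1ccccc1)(c1ccccc1)C(C)(C)C)C(=O)O[C@H]1C(=O)C(CO[Si](c2ccccc2)(c2ccccc2)C(C)(C)C)=C[C@H](OC(=O)C(C)C)[C@@H]1C(C)C
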